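**Plan**
- Retrosynthesis: the two ring B phenols are unmasked last from benzyl ethers. Removing the C4 carbonyl oxygen then leads back to a 3-methoxyflavylium cation.
- Enabling feature (flavone numbering): without its C4 oxygen, ring C is a pyrylium. C4 is the formyl carbon of a ring A salicylaldehyde whose phenol oxygen is O1. C3, with its methoxy group, is the CH2 of a ring B aryl methoxymethyl ketone whose carbonyl carbon is C2. Cutting C3=C4 and O1–C2 therefore gives two simple arenes.
- The ketone is cut at C1'–C2 into an aryllithium (from brominated, dibenzylated 2-methoxyhydroquinone) and the Weinreb amide of methoxyacetic acid.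
- Forward: ring B is benzylated, brominated and acylated (steps 1–3). Ring C is closed onto the intact ring A aldehyde as a flavylium salt (step 4). C4 is oxygenated to the chromone (step 5), and hydrogenolysis frees the phenols (step 6).
- Stereochemistry: the target has no stereocentre and no stereogenic double bond, so nothing has to be set.

Key step: step 4

Assumption: the target is read as 2',5'-dihydroxy-3,4',7,8-tetramethoxyflavone (achiral). Flavone numbering is used throughout (ring C: O1, C2, C3, C4; ring A: C4a to C8a; ring B: C1' to C6').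

Step 1
Reactants: 1 2-methoxyhydroquinone
Product: 2 1,4-bis(benzyloxy)-2-methoxybenzene
Conditions: BnBr, K2CO3, degassed DMF, N2, rt to 60 °C
Reagents that add atoms: benzyl bromide, BrCc1ccccc1
Why: Williamson etherification of both phenols; exclusion of air should prevent oxidation of the hydroquinone to the quinone before alkylation.

Step 2
Reactants: 2 1,4-bis(benzyloxy)-2-methoxybenzene
Product: 3 1,4-bis(benzyloxy)-2-bromo-5-methoxybenzene
Conditions: NBS, MeCN, 0 °C to rt, dark
Reagents that add atoms: N-bromosuccinimide, O=C1CCC(=O)N1Br
Why: Electrophilic aromatic bromination should go to the one position that is para to the methoxy group, ortho to a benzyloxy group and not flanked by two substituents, as in the bromination of 1,2,4-trialkoxybenzenes.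

Step 3
Reactants: 3 1,4-bis(benzyloxy)-2-bromo-5-methoxybenzene; 4 N,2-dimethoxy-N-methylacetamide
Product: 7 1-[2,5-bis(benzyloxy)-4-methoxyphenyl]-2-methoxyethanone, via aryllithium 5 (not isolated), via lithium hemiaminal alkoxide 6 (not isolated)
Conditions: n-BuLi, THF, −78 °C; then 4, −78 to 0 °C; 1 M aq. HCl
Reagents that add atoms: none
Why: Bromine–lithium exchange followed by Weinreb ketone synthesis, in which the chelated tetrahedral adduct 6 stops the addition at the ketone stage; the Lewis-acid-free conditions avoid the loss of CO from a methoxyacetyl cation and of the ortho benzyl group that a Friedel–Crafts acylation would risk.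

Step 4
Reactants: 7 1-[2,5-bis(benzyloxy)-4-methoxyphenyl]-2-methoxyethanone; 8 2-hydroxy-3,4-dimethoxybenzaldehyde
Product: 10 2-[2,5-bis(benzyloxy)-4-methoxyphenyl]-3,7,8-trimethoxychromenylium chloride, via chalcone 9 (not isolated)
Conditions: HCl (g), dry EtOAc/AcOH, 0 °C, then 0–5 °C; Et2O to precipitate the salt
Reagents that add atoms: hydrogen chloride, Cl
Why: Under dry HCl the ketone enolises at its only enolisable carbon, the methoxy-bearing CH2, and adds to the protonated aldehyde; loss of water gives the 2-hydroxy-α-methoxychalcone 9 and with it the C3=C4 bond. Acid equilibrates the enone geometry so that the phenol oxygen can reach the protonated ketone carbon, and a second dehydration delivers the aromatic benzopyrylium cation with the new O1–C2 bond. The closest known reaction type is the Robinson-type acid-catalysed synthesis of flavylium salts from salicylaldehydes and aryl ketones, aryl alkoxymethyl ketones included. Ring C closes by 6-exo-trig attack of the phenol oxygen on the activated carbonyl, followed by aromatising loss of water. No stereocentre is created. The step needs one sense of aldol addition and one cyclisation mode: the aldehyde cannot enolise, the ketone has a single enolisable position, and the ring A hydroxyl is the only free phenol because both ring B oxygens are benzylated, while the low temperature and the absence of water and bromide should spare the benzyl ethers.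

Step 5
Reactants: 10 2-[2,5-bis(benzyloxy)-4-methoxyphenyl]-3,7,8-trimethoxychromenylium chloride
Product: 12 2-[2,5-bis(benzyloxy)-4-methoxyphenyl]-3,7,8-trimethoxy-4H-chromen-4-one, via C4 tert-butyl peroxide 11 (not isolated)
Conditions: t-BuOOH (anhydrous, in decane), Et3N, CH2Cl2, −20 °C; then DBU, 0 °C to rt
Reagents that add atoms: tert-butyl hydroperoxide, CC(C)(C)OO
Why: Proposed new method: C2 of cation 10 is shielded by the ortho-benzyloxyaryl group and the 3-methoxy group, so tert-butylperoxide anion should add at the open C4 to give peroxide 11 (a C2 adduct has no hydrogen to lose and can re-ionise), and DBU then removes the benzylic, allylic C4–H with O–O cleavage, expelling tert-butoxide and forming the conjugated chromone irreversibly; the closest known reaction types are the capture of xanthylium-type cations by hydroperoxides to give mixed peroxides and the base-induced Kornblum–DeLaMare fragmentation of secondary benzylic tert-butyl peroxides to ketones.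

Step 6
Reactants: 12 2-[2,5-bis(benzyloxy)-4-methoxyphenyl]-3,7,8-trimethoxy-4H-chromen-4-one
Product: 13 diplotrin A (2-(2,5-dihydroxy-4-methoxyphenyl)-3,7,8-trimethoxy-4H-chromen-4-one)
Conditions: H2 (1 atm), Pd/C, EtOAc/MeOH, rt; work-up under Ar
Reagents that add atoms: none
Why: Catalytic hydrogenolysis of the two benzyl aryl ethers, which should leave the tetrasubstituted C2=C3 bond of the chromone (a vinylogous ester) and the four methyl ethers untouched.

**Compound list**
1 | 2-methoxyhydroquinone (2-methoxybenzene-1,4-diol) | COc1cc(O)ccc1O | starting material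
2 | 1,4-bis(benzyloxy)-2-methoxybenzene | COc1cc(OCc2ccccc2)ccc1OCc1ccccc1 | intermediate
3 | 1,4-bis(benzyloxy)-2-bromo-5-methoxybenzene | COc1cc(OCc2ccccc2)c(Br)cc1OCc1ccccc1 | intermediate
4 | N,2-dimethoxy-N-methylacetamide | COCC(=O)N(C)OC | starting material
5 | [2,5-bis(benzyloxy)-4-methoxyphenyl]lithium | [Li]c1cc(OCc2ccccc2)c(OC)cc1OCc1ccccc1 | intermediate (not isolated)
6 | lithium 1-[2,5-bis(benzyloxy)-4-methoxyphenyl]-2-methoxy-1-[methoxy(methyl)amino]ethan-1-olate (racemic) | [Li]OC(COC)(N(C)OC)c1cc(OCc2ccccc2)c(OC)cc1OCc1ccccc1 | intermediate (not isolated)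
7 | 1-[2,5-bis(benzyloxy)-4-methoxyphenyl]-2-methoxyethanone | COCC(=O)c1cc(OCc2ccccc2)c(OC)cc1OCc1ccccc1 | intermediate
8 | 2-hydroxy-3,4-dimethoxybenzaldehyde | COc1ccc(C=O)c(O)c1OC | starting material
9 | (Z)-1-[2,5-bis(benzyloxy)-4-methoxyphenyl]-3-(2-hydroxy-3,4-dimethoxyphenyl)-2-methoxyprop-2-en-1-one | COc1ccc(/C=C(\OC)C(=O)c2cc(OCc3ccccc3)c(OC)cc2OCc2ccccc2)c(O)c1OC | intermediate (not isolated)
10 | 2-[2,5-bis(benzyloxy)-4-methoxyphenyl]-3,7,8-trimethoxychromenylium chloride | COc1cc(OCc2ccccc2)c(-c2[o+]c3c(OC)c(OC)ccc3cc2OC)cc1OCc1ccccc1.[Cl-] | intermediate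
11 | 2-[2,5-bis(benzyloxy)-4-methoxyphenyl]-4-(tert-butylperoxy)-3,7,8-trimethoxy-4H-chromene (racemic) | COC1=C(c2cc(OCc3ccccc3)c(OC)cc2OCc2ccccc2)Oc2c(OC)c(OC)ccc2C1OOC(C)(C)C | intermediate (not isolated)
12 | 2-[2,5-bis(benzyloxy)-4-methoxyphenyl]-3,7,8-trimethoxy-4H-chromen-4-one | COc1cc(OCc2ccccc2)c(-c2oc3c(OC)c(OC)ccc3c(=O)c2OC)cc1OCc1ccccc1 | intermediate
13 | diplotrin A | COc1cc(O)c(-c2oc3c(OC)c(OC)ccc3c(=O)c2OC)cc1O | target

**Step count**
Total step count: 6
Longest linear sequence: 6 steps (1 to 13)

**Steps most likely to fail, with fallbacks**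

Step 5 (C4 oxygenation of the cation). The peroxide anion may add at C2 instead of C4 and the adduct may fragment with ring opening, or traces of water may open the pyrylium ring to the chalcone before the Kornblum–DeLaMare fragmentation can occur. The fallback builds the chromone carbonyl by known flavonol chemistry; it sets out from 3 and comes back at 12. Aryllithium 5, made from 3 as in step 3, is quenched with DMF to give 2,5-bis(benzyloxy)-4-methoxybenzaldehyde F1. Claisen–Schmidt condensation of this aldehyde with commercial 1-(2-hydroxy-3,4-dimethoxyphenyl)ethanone (CC(=O)c1ccc(OC)c(OC)c1O; KOH, EtOH) should give (E)-3-[2,5-bis(benzyloxy)-4-methoxyphenyl]-1-(2-hydroxy-3,4-dimethoxyphenyl)prop-2-en-1-one F2. Algar–Flynn–Oyamada oxidation (H2O2, NaOH, MeOH, 0 °C) should convert the chalcone into 2-[2,5-bis(benzyloxy)-4-methoxyphenyl]-3-hydroxy-7,8-dimethoxy-4H-chromen-4-one F3. O-Methylation of the 3-hydroxyl (MeI, K2CO3, acetone) then gives 12, which enters step 6 unchanged.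

Step 4 (flavylium condensation). The benzyl ether ortho to the ketone may be lost under prolonged exposure to HCl, or the sequence may stall at the open chalcone because the hindered, electron-rich ketone carbonyl resists ring closure. The fallback separates C–C bond formation from cyclisation; it sets out from 7 and 8 and comes back at 10. Aldehyde 8 is protected (MOMCl, i-Pr2NEt, CH2Cl2) as 3,4-dimethoxy-2-(methoxymethoxy)benzaldehyde F4. Base-mediated Claisen–Schmidt condensation with ketone 7 (KOH, EtOH) should give (Z)-1-[2,5-bis(benzyloxy)-4-methoxyphenyl]-3-[3,4-dimethoxy-2-(methoxymethoxy)phenyl]-2-methoxyprop-2-en-1-one F5. Brief treatment with anhydrous HCl in MeOH/EtOAc at 0 °C then removes the acetal and closes the ring by cyclodehydration to flavylium chloride 10; the acid contact time is far shorter than in the one-pot condensation.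

Step 3 (aryllithium acylation). The aryllithium may deprotonate the Weinreb amide at its α-carbon, or the negative charge may migrate to the neighbouring benzylic position, and both processes return debrominated arene. The fallback replaces the organometallic acylation by an electrophilic one; it sets out from 2 and comes back at 7. Friedel–Crafts acylation of 2 with methoxyacetyl chloride (COCC(=O)Cl) and SnCl4 in CH2Cl2 at −78 to −20 °C should acylate the same ring position that step 2 brominates. The temperature is kept low to limit decarbonylation of the acylium ion and Lewis-acid cleavage of the ortho benzyl ether. This fallback makes no compound outside the list (F0).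

**Further compounds**
F1 | step 5 | 2,5-bis(benzyloxy)-4-methoxybenzaldehyde | COc1cc(OCc2ccccc2)c(C=O)cc1OCc1ccccc1
F2 | step 5 | (E)-3-[2,5-bis(benzyloxy)-4-methoxyphenyl]-1-(2-hydroxy-3,4-dimethoxyphenyl)prop-2-en-1-one | COc1ccc(C(=O)/C=C/c2cc(OCc3ccccc3)c(OC)cc2OCc2ccccc2)c(O)c1OC
F3 | step 5 | 2-[2,5-bis(benzyloxy)-4-methoxyphenyl]-3-hydroxy-7,8-dimethoxy-4H-chromen-4-one | COc1cc(OCc2ccccc2)c(-c2oc3c(OC)c(OC)ccc3c(=O)c2O)cc1OCc1ccccc1
F4 | step 4 | 3,4-dimethoxy-2-(methoxymethoxy)benzaldehyde | COCOc1c(C=O)ccc(OC)c1OC
F5 | step 4 | (Z)-1-[2,5-bis(benzyloxy)-4-methoxyphenyl]-3-[3,4-dimethoxy-2-(methoxymethoxy)phenyl]-2-methoxyprop-2-en-1-one | COCOc1c(/C=C(\OC)C(=O)c2cc(OCc3ccccc3)c(OC)cc2OCc2ccccc2)ccc(OC)c1OC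
F0 | step 3 | none | none
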